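The numbers in the tables were generated by integration for substances that don't exist, and the scatter is random.

If each electrophile that reacts takes one nucleophile, the excess of nucleophile over electrophile stays at its charged value. For a step first order in each, the logarithm of their ratio then climbs in a straight line, with a slope proportional to that excess. I test this on two earlier runs and use it on two new flasks, winter and noon.

in all of them: electrophile 0.090 M; gas 41 mM (held)

| flask | nucleophile | remark | time |
|---|---|---|---|
| green | 1.5 equiv | run made earlier |  |
| grey | 2.7 equiv | run made earlier |  |
| winter | 1.30 equiv |  | 20 min |
| noon | 2.00 equiv |  | 20 min |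

| run | time / min | electrophile / % | target / % |
|---|---|---|---|
| green | 2.00 | 81.0 | 14.1 |
| green | 4.00 | 72.2 | 24.0 |
| green | 6.00 | 61.9 | 29.7 |
| green | 8.00 | 54.8 | 33.7 |
| green | 10.0 | 49.5 | 40.6 |
| grey | 0.833 | 86.3 | 11.6 |
| grey | 2.50 | 68.0 | 25.4 |
| grey | 5.00 | 48.9 | 40.3 |
| grey | 8.00 | 36.6 | 53.3 |
| grey | 10.0 | 29.3 | 59.9 |

(readings scatter by 1 percentage point)

- what was read earlier has a scatter of 1 percentage point, one standard deviation
- at the start none of the gas is in solution
- what has gone from electrophile into another species counts as reacted, even if it can come back

1. part of the electrophile that has reacted at the end, winter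
2. part of the electrophile that has reacted at the end, noon
3. what raising the equivalents of nucleophile from its lowest to its highest value here does to the part of the electrophile that has reacted (changes below 5 percentage points count as none) (it rises / it falls / no change)

At 10.0 min, one thing looks wrong. Grey is charged with 1.80 times the nucleophile of green, yet it has reacted 1.40 times as much electrophile, the limiting reagent by charge. In powers of ten the gap nearly closes: the electrophile has fallen 0.533 decades in grey and 0.305 in green, a ratio of 1.75. A decade removes a fixed share of what is left, so percentages flatten as the logarithm climbs.

Allowing for the nucleophile used, green's last reading gives 0.0254 min⁻¹ and grey's gives 0.0236 min⁻¹. Their mean, 0.0245 min⁻¹, is my decade rate: the climb in the base-ten logarithm of nucleophile over electrophile, per minute and per equivalent of excess.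

Over 20 min, that ratio grows by a factor r. With b the equivalents, the part reacted is b(r−1)/(br−1). Winter has r = 1.40, which gives 63.6%. Noon has r = 3.09, which gives 80.7%, more than winter.

The forecast gives 62% and 79%, both below my figures, and for the part reacted from the lowest to the highest nucleophile it says it rises: “More nucleophile raises conversion”.

The flask gives 61.9% for winter and 75.2% for noon, so it rises by 13 percentage points. My reckoning stands 1.7 points and 5.5 points too high.

    electrophile ⇌ dormant form (K = 0.430, k = 0.0240 min⁻¹)
    gas ⇌ free base, rate k2*(csat - [free base]) (kL = 0.930 min⁻¹)
    nucleophile + acid set free ⇌ protonated nucleophile, settled at all times (K = 270 L mol⁻¹)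
    acid set free + free base ⇌ salt of the base (K = 11000 L mol⁻¹, k = 1.60 L mol⁻¹ min⁻¹)
    electrophile + nucleophile → acid set free + target (k = 0.580 L mol⁻¹ min⁻¹)

In winter as charged, the electrophile's half-life is 10 min by the step to target, shorter than the 29 min by forward loss to the dormant form. At 20.0 min, winter holds more target, 46.6%, than dormant form, 15.3%.

For the winter flask read at 80 min, the decade rate gives r = 3.88 and so 92.6% reacted. The computed flask gives 80.3%, with 17% of its nucleophile charge still there, unbound.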